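The cyclohexene C3a–C4–C5–C6=C7–C7a (hexahydro-1H-indene numbering: C1 CHMe, C2 C=O, C3 CHEt, C4/C5 quaternary) is a Diels–Alder retron, and its new bond C3a–C7a is also the last bond of the cyclopentane C1–C2–C3–C3a–C7a. A thermal intramolecular Diels–Alder reaction of an open-chain (E,E,E)-triene/(E)-enoate therefore closes both rings in one operation and sets C3a, C4, C5 and C7a, including the adjacent quaternary pair. The precursor carries only C1, C3 and a C2 carbinol (oxidised afterwards), made by one organocatalytic hydroxymethylation and one reagent-controlled propargylation; allylic strain relays their configuration to the four new centres.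

Key step: step 13

Remark: "future C1 … C7a" refers to the indene numbering above; acyclic intermediates carry their own IUPAC locants.
Remark: small reagents that deliver atoms (CH2O, MeI, EtMgBr, I2, CBr4, PPh3, MsCl, TBSCl) are given under "Reagents that add atoms" and are not numbered.

Step 1
Reactants: 1 (R)-but-3-yn-2-ol
Product: 3 (R)-pent-3-yn-2-ol, via dilithium salt 2 (not isolated)
Conditions: n-BuLi (2.1 equiv), THF, −78 → −20 °C; MeI, −78 °C → rt; H2O
Reagents that add atoms: iodomethane, CI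
Why: Alkyne C-alkylation: the dianion should react with iodomethane at the acetylide carbon only (the lithium alkoxide is a poor nucleophile in THF), and the carbinol stereocentre is not involved.

Step 2
Reactants: 3 (R)-pent-3-yn-2-ol
Product: 4 (R)-pent-3-yn-2-yl methanesulfonate
Conditions: MsCl, Et3N, CH2Cl2, −78 → 0 °C
Reagents that add atoms: methanesulfonyl chloride, CS(=O)(=O)Cl
Why: Mesylation takes place at oxygen, so the (R) configuration is retained.

Step 3
Reactants: 5 (E)-cinnamaldehyde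
Product: 6 (E)-(4,4-dibromobuta-1,3-dien-1-yl)benzene
Conditions: CBr4, PPh3, CH2Cl2, 0 °C
Reagents that add atoms: tetrabromomethane, BrC(Br)(Br)Br
Why: First stage of the Corey–Fuchs reaction (dibromomethylenation of the aldehyde); the styryl double bond keeps its E geometry.

Step 4
Reactants: 6 (E)-(4,4-dibromobuta-1,3-dien-1-yl)benzene
Product: 8 (E)-but-1-en-3-yn-1-ylbenzene, via lithium acetylide 7 (not isolated)
Conditions: n-BuLi (2.1 equiv), THF, −78 °C; H2O
Reagents that add atoms: none
Why: Second stage of the Corey–Fuchs reaction: bromine–lithium exchange, 1,2-shift of the carbenoid to the alkyne and deprotonation give the acetylide, which water protonates to the terminal enyne.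

Step 5
Reactants: 8 (E)-but-1-en-3-yn-1-ylbenzene
Product: 10 [(1E,3E)-3-ethyl-4-iodobuta-1,3-dien-1-yl]benzene, via dienylcopper 9 (not isolated)
Conditions: EtMgBr, CuBr·SMe2, Et2O/Me2S, −45 → −25 °C; I2, THF, −50 → 0 °C
Reagents that add atoms: ethylmagnesium bromide, CC[Mg]Br; iodine, II
Why: Normant carbocupration: ethylcopper should add syn across the terminal alkyne with ethyl on the internal carbon, and iodinolysis of the C–Cu bond with retention leaves iodine cis to ethyl, i.e. the (1E,3E)-iodide.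

Step 6
Reactants: 11 methyl 2-bromobutanoate (racemic)
Product: 13 methyl 2-(triphenyl-λ5-phosphanylidene)butanoate, via phosphonium bromide 12 (not isolated)
Conditions: PPh3, toluene, 90 °C; aq. NaOH, CH2Cl2, rt
Reagents that add atoms: triphenylphosphine, c1ccc(cc1)P(c1ccccc1)c1ccccc1
Why: SN2 quaternisation of the α-bromo ester and deprotonation give the stabilised Wittig ylide; the stereocentre of racemic 11 is erased.

Step 7
Reactants: 14 butanal
Product: 15 (S)-2-(hydroxymethyl)butanal
Conditions: 37% aq. CH2O, (R)-α,α-diphenylprolinol trimethylsilyl ether (10 mol%), pH 7 phosphate buffer, toluene, rt; crude used at once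
Reagents that add atoms: formaldehyde, C=O
Why: Organocatalytic enamine cross-aldol (α-hydroxymethylation): the (E)-enamine of butanal adds to formaldehyde on the face not shielded by the diphenyl(silyloxy)methyl group, which by the usual sense of this catalyst class should give the (S) centre (future C3) from the (R)-catalyst.

Step 8
Reactants: 15 (S)-2-(hydroxymethyl)butanal
Product: 16 (S)-2-{[(tert-butyldimethylsilyl)oxy]methyl}butanal
Conditions: TBSCl, imidazole, CH2Cl2, 0 °C
Reagents that add atoms: tert-butyldimethylsilyl chloride, CC(C)(C)[Si](C)(C)Cl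
Why: Silylation of the primary hydroxyl under imidazole buffering should turn the labile hydroxy aldehyde (and its hemiacetal oligomers) into a configurationally stable α-branched β-silyloxy aldehyde.

Step 9
Reactants: 16 (S)-2-{[(tert-butyldimethylsilyl)oxy]methyl}butanal; 4 (R)-pent-3-yn-2-yl methanesulfonate
Product: 18 (2S,3S,4S)-1-[(tert-butyldimethylsilyl)oxy]-2-ethyl-4-methylhept-5-yn-3-ol, via allenylzinc 17 (not isolated)
Conditions: Pd(OAc)2 (5 mol%), PPh3 (5 mol%), Et2Zn (3 equiv), THF, −78 → −20 °C; aq. NH4Cl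
Reagents that add atoms: none
Why: Marshall propargylation: anti SN2' oxidative addition of Pd(0) to (R)-4, Pd-to-Zn exchange to the (P)-allenylzinc and cyclic SE2' addition to the aldehyde should give the anti homopropargylic alcohol with net inversion at the former carbinol carbon, so the reagent fixes C4 (future C1) and C3 of 18 as S, a pairing that coincides with Felkin addition to (S)-16.

Step 10
Reactants: 18 (2S,3S,4S)-1-[(tert-butyldimethylsilyl)oxy]-2-ethyl-4-methylhept-5-yn-3-ol; 10 [(1E,3E)-3-ethyl-4-iodobuta-1,3-dien-1-yl]benzene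
Product: 21 (2S,3S,4S,5E,7E,9E)-1-[(tert-butyldimethylsilyl)oxy]-2,8-diethyl-4,6-dimethyl-10-phenyldeca-5,7,9-trien-3-ol, via alkenylzirconocene 19 (not isolated), via alkenylzinc chloride 20 (not isolated)
Conditions: Cp2Zr(H)Cl (2.2 equiv), THF, rt → 45 °C; ZnCl2, 0 °C; 10, Pd(PPh3)4 (5 mol%), rt
Reagents that add atoms: none
Why: One-pot hydrozirconation–Negishi coupling: syn H–Zr addition should place zirconium on the less hindered, methyl-bearing alkyne carbon (the first equivalent is consumed by the hydroxyl), and Zr-to-Zn exchange and Pd-catalysed coupling proceed with retention at both sp2 carbons to give the (5E,7E,9E)-triene.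

Step 11
Reactants: 21 (2S,3S,4S,5E,7E,9E)-1-[(tert-butyldimethylsilyl)oxy]-2,8-diethyl-4,6-dimethyl-10-phenyldeca-5,7,9-trien-3-ol
Product: 22 (2S,3S,4S,5E,7E,9E)-2,8-diethyl-4,6-dimethyl-10-phenyldeca-5,7,9-triene-1,3-diol
Conditions: TBAF, THF, 0 °C → rt
Reagents that add atoms: none
Why: Fluoride cleavage of the primary silyl ether (desilylation); no stereocentre is touched.

Step 12
Reactants: 22 (2S,3S,4S,5E,7E,9E)-2,8-diethyl-4,6-dimethyl-10-phenyldeca-5,7,9-triene-1,3-diol; 13 methyl 2-(triphenyl-λ5-phosphanylidene)butanoate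
Product: 24 methyl (2E,4S,5S,6S,7E,9E,11E)-2,4,10-triethyl-5-hydroxy-6,8-dimethyl-12-phenyldodeca-2,7,9,11-tetraenoate, via hydroxy aldehyde 23 (not isolated)
Conditions: TEMPO (10 mol%), PhI(OAc)2 (1.1 equiv), CH2Cl2, rt; then 13 (3 equiv), rt → 40 °C
Reagents that add atoms: none
Why: Chemoselective TEMPO/PhI(OAc)2 oxidation of the primary hydroxyl, followed in the same flask by Wittig olefination with the stabilised α-branched ylide, should give the (E)-trisubstituted enoate under neutral conditions that spare the α-stereocentre of 23.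

Step 13
Reactants: 24 methyl (2E,4S,5S,6S,7E,9E,11E)-2,4,10-triethyl-5-hydroxy-6,8-dimethyl-12-phenyldodeca-2,7,9,11-tetraenoate
Product: 25 methyl (1S,2S,3S,3aR,4R,5S,7aR)-3,4,5-triethyl-2-hydroxy-1,7-dimethyl-5-[(E)-2-phenylethenyl]-2,3,3a,4,5,7a-hexahydro-1H-indene-4-carboxylate
Conditions: toluene (0.01 M), BHT (cat.), 100 °C, argon, dark
Reagents that add atoms: none
Why: The enoate C3a=C4 adds suprafacially across the diene C7a=C7–C6=C5 in a concerted, thermally allowed [4+2] cycloaddition (type-1 intramolecular Diels–Alder reaction of a 1,6,8-nonatriene), forming C3a–C7a and C4–C5. The cyclohexene is closed by the cycloaddition itself and the cyclopentane by the same C3a–C7a bond, a five-membered closure over the three-atom tether C1–C2–C3, so the tether-anti transition state with the ester endo (under the diene) is expected and gives the trans ring fusion. The E geometry of the enoate and of both diene double bonds is transferred stereospecifically, which places CO2Me cis to the styryl group and the ethyl groups on C4 and C5 cis to each other. The diene face is selected by the C1 and C3 centres: 1,3-allylic strain with the C7 methyl and with the C4 ethyl group holds C1–H and C3–H in the planes of diene and dienophile, so the partner should approach anti to the C1 methyl and the C3 ethyl group, which sets C7a (R), C3a (R), C4 (R) and C5 (S); the two centres reinforce each other and the C2 hydroxyl is a spectator. The step needs endo/exo selectivity, which rests on secondary overlap of the ester and on the strain of the alternative cis-fused tether arrangement, and periselectivity, which is secured because only the C7a=C7–C6=C5 diene can reach the dienophile through a five-membered ring.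

Step 14
Reactants: 25 methyl (1S,2S,3S,3aR,4R,5S,7aR)-3,4,5-triethyl-2-hydroxy-1,7-dimethyl-5-[(E)-2-phenylethenyl]-2,3,3a,4,5,7a-hexahydro-1H-indene-4-carboxylate
Product: 26 (1S,2S,3S,3aR,4R,5S,7aR)-3,4,5-triethyl-2-hydroxy-1,7-dimethyl-5-[(E)-2-phenylethenyl]-2,3,3a,4,5,7a-hexahydro-1H-indene-4-carboxylic acid
Conditions: NaSEt (5 equiv), DMF, 90 °C; aq. HCl
Reagents that add atoms: none
Why: SN2 O-demethylation by thiolate at the unhindered methyl carbon (ester dealkylation) avoids attack at the carbonyl shielded by the quaternary carbons C4 and C5, and no epimerisable centre is present at this stage.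

Step 15
Reactants: 26 (1S,2S,3S,3aR,4R,5S,7aR)-3,4,5-triethyl-2-hydroxy-1,7-dimethyl-5-[(E)-2-phenylethenyl]-2,3,3a,4,5,7a-hexahydro-1H-indene-4-carboxylic acid
Product: 27 (1S,3S,3aR,4R,5S,7aR)-3,4,5-triethyl-1,7-dimethyl-2-oxo-5-[(E)-2-phenylethenyl]-2,3,3a,4,5,7a-hexahydro-1H-indene-4-carboxylic acid
Conditions: Dess–Martin periodinane, NaHCO3, CH2Cl2, 0 °C → rt
Reagents that add atoms: none
Why: Dess–Martin oxidation of the C2 carbinol under bicarbonate buffer; C1 and C3 become α-centres only now, and since each substituent is trans to its ring-fusion neighbour (the arrangement expected to be thermodynamically preferred) no epimerisation is anticipated.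

Compound list
1 | (R)-but-3-yn-2-ol | C[C@@H](O)C#C | starting material
2 | dilithium salt of 1 (lithium alkoxide, lithium acetylide) | C[C@@H](O[Li])C#C[Li] | intermediate
3 | (R)-pent-3-yn-2-ol | C[C@@H](O)C#CC | intermediate
4 | (R)-pent-3-yn-2-yl methanesulfonate | C[C@@H](OS(C)(=O)=O)C#CC | intermediate
5 | (E)-cinnamaldehyde | O=C/C=C/c1ccccc1 | starting material
6 | (E)-(4,4-dibromobuta-1,3-dien-1-yl)benzene | BrC(Br)=C/C=C/c1ccccc1 | intermediate
7 | lithium (E)-4-phenylbut-3-en-1-yn-1-ide | [Li]C#C/C=C/c1ccccc1 | intermediate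
8 | (E)-but-1-en-3-yn-1-ylbenzene | C#C/C=C/c1ccccc1 | intermediate
9 | [(1E,3E)-2-ethyl-4-phenylbuta-1,3-dien-1-yl]copper (MgBr2 complex) | [Cu]/C=C(\CC)/C=C/c1ccccc1 | intermediate
10 | [(1E,3E)-3-ethyl-4-iodobuta-1,3-dien-1-yl]benzene | I/C=C(\CC)/C=C/c1ccccc1 | intermediate
11 | methyl 2-bromobutanoate (racemic) | CCC(Br)C(=O)OC | starting material
12 | (1-methoxy-1-oxobutan-2-yl)triphenylphosphonium bromide | CCC(C(=O)OC)[P+](c1ccccc1)(c1ccccc1)c1ccccc1.[Br-] | intermediate
13 | methyl 2-(triphenyl-λ5-phosphanylidene)butanoate | CCC(C(=O)OC)=P(c1ccccc1)(c1ccccc1)c1ccccc1 | intermediate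
14 | butanal | CCCC=O | starting material
15 | (S)-2-(hydroxymethyl)butanal | CC[C@@H](CO)C=O | intermediate
16 | (S)-2-{[(tert-butyldimethylsilyl)oxy]methyl}butanal | CC[C@@H](CO[Si](C)(C)C(C)(C)C)C=O | intermediate
17 | (P)-ethyl(penta-2,3-dien-2-yl)zinc | CC[Zn]C(C)=[C@@]=C([H])C | intermediate
18 | (2S,3S,4S)-1-[(tert-butyldimethylsilyl)oxy]-2-ethyl-4-methylhept-5-yn-3-ol | CC[C@@H](CO[Si](C)(C)C(C)(C)C)[C@@H](O)[C@@H](C)C#CC | intermediate
19 | (E)-alkenyl(chloro)zirconocene from 18, Zr on the methyl-bearing alkene carbon, hydroxyl as chlorozirconocene alkoxide | CC[C@@H](CO[Si](C)(C)C(C)(C)C)[C@@H](O[Zr](Cl)(C1C=CC=C1)C1C=CC=C1)[C@@H](C)/C=C(\C)[Zr](Cl)(C1C=CC=C1)C1C=CC=C1 | intermediate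
20 | (E)-alkenylzinc chloride from 19 | CC[C@@H](CO[Si](C)(C)C(C)(C)C)[C@@H](O[Zr](Cl)(C1C=CC=C1)C1C=CC=C1)[C@@H](C)/C=C(\C)[Zn]Cl | intermediate
21 | (2S,3S,4S,5E,7E,9E)-1-[(tert-butyldimethylsilyl)oxy]-2,8-diethyl-4,6-dimethyl-10-phenyldeca-5,7,9-trien-3-ol | CC[C@@H](CO[Si](C)(C)C(C)(C)C)[C@@H](O)[C@@H](C)/C=C(\C)/C=C(\CC)/C=C/c1ccccc1 | intermediate
22 | (2S,3S,4S,5E,7E,9E)-2,8-diethyl-4,6-dimethyl-10-phenyldeca-5,7,9-triene-1,3-diol | CC[C@@H](CO)[C@@H](O)[C@@H](C)/C=C(\C)/C=C(\CC)/C=C/c1ccccc1 | intermediate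
23 | (2R,3S,4S,5E,7E,9E)-2,8-diethyl-3-hydroxy-4,6-dimethyl-10-phenyldeca-5,7,9-trienal | CC[C@@H](C=O)[C@@H](O)[C@@H](C)/C=C(\C)/C=C(\CC)/C=C/c1ccccc1 | intermediate
24 | methyl (2E,4S,5S,6S,7E,9E,11E)-2,4,10-triethyl-5-hydroxy-6,8-dimethyl-12-phenyldodeca-2,7,9,11-tetraenoate | CC[C@@H](/C=C(\CC)C(=O)OC)[C@@H](O)[C@@H](C)/C=C(\C)/C=C(\CC)/C=C/c1ccccc1 | intermediate
25 | methyl (1S,2S,3S,3aR,4R,5S,7aR)-3,4,5-triethyl-2-hydroxy-1,7-dimethyl-5-[(E)-2-phenylethenyl]-2,3,3a,4,5,7a-hexahydro-1H-indene-4-carboxylate | CC[C@@H]1[C@@H](O)[C@@H](C)[C@@H]2C(C)=C[C@@](/C=C/c3ccccc3)(CC)[C@](CC)(C(=O)OC)[C@H]21 | intermediate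
26 | (1S,2S,3S,3aR,4R,5S,7aR)-3,4,5-triethyl-2-hydroxy-1,7-dimethyl-5-[(E)-2-phenylethenyl]-2,3,3a,4,5,7a-hexahydro-1H-indene-4-carboxylic acid | CC[C@@H]1[C@@H](O)[C@@H](C)[C@@H]2C(C)=C[C@@](/C=C/c3ccccc3)(CC)[C@](CC)(C(=O)O)[C@H]21 | intermediate
27 | (1S,3S,3aR,4R,5S,7aR)-3,4,5-triethyl-1,7-dimethyl-2-oxo-5-[(E)-2-phenylethenyl]-2,3,3a,4,5,7a-hexahydro-1H-indene-4-carboxylic acid | CC[C@@H]1C(=O)[C@@H](C)[C@@H]2C(C)=C[C@@](/C=C/c3ccccc3)(CC)[C@](CC)(C(=O)O)[C@H]21 | target

Total step count: 15.
Longest linear sequence: 9 steps (steps 7–15 from butanal; the branches through steps 1–2 and 3–5 are equally long).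

Steps most likely to fail

Step 13. At the temperature needed to join two fully substituted carbons the preference for the ester-endo, trans-fused transition state over the cis-fused one may be small, and a 1,5-hydrogen shift from the Z-ethyl group of the diene or oligomerisation may compete. The fallback sets out from 24 and returns at 26. DIBAL-H (CH2Cl2, −78 °C) should reduce the ester to (2E,4S,5S,6S,7E,9E,11E)-2,4,10-triethyl-6,8-dimethyl-12-phenyldodeca-2,7,9,11-tetraene-1,5-diol F1, whose allylic hydroxyl alone is oxidised by MnO2 to (2E,4S,5S,6S,7E,9E,11E)-2,4,10-triethyl-5-hydroxy-6,8-dimethyl-12-phenyldodeca-2,7,9,11-tetraenal F2. The enal is a stronger dienophile and would be cyclised under Lewis-acid activation (Me2AlCl, 2.2 equiv, CH2Cl2, −40 °C; the first equivalent caps the hydroxyl), where carbonyl-endo control is tighter, to (1S,2S,3S,3aR,4R,5S,7aR)-3,4,5-triethyl-2-hydroxy-1,7-dimethyl-5-[(E)-2-phenylethenyl]-2,3,3a,4,5,7a-hexahydro-1H-indene-4-carbaldehyde F3. Pinnick oxidation (NaClO2, NaH2PO4, 2-methylbut-2-ene, t-BuOH/H2O) then gives 26.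

Step 10. Hydrozirconation next to a zirconium alkoxide may lose regiocontrol, and the hindered alkenylmetal may be protonated or reduced before it transmetalates and couples. The fallback sets out from 18 and returns at 22; it separates the events and reverses the coupling polarity. TESOTf/2,6-lutidine gives the C3 triethylsilyl ether of 18, tert-butyl{[(2S,3S,4S)-2-ethyl-4-methyl-3-[(triethylsilyl)oxy]hept-5-yn-1-yl]oxy}dimethylsilane F4. Hydrozirconation and iodinolysis (Cp2Zr(H)Cl, THF; I2) give the isolable tert-butyl{[(2S,3S,4S,5E)-2-ethyl-6-iodo-4-methyl-3-[(triethylsilyl)oxy]hept-5-en-1-yl]oxy}dimethylsilane F5, which can be purified from any regioisomer. Iodide 10 is converted (t-BuLi, Et2O, −78 °C; i-PrOBpin) into 2-[(1E,3E)-2-ethyl-4-phenylbuta-1,3-dien-1-yl]-4,4,5,5-tetramethyl-1,3,2-dioxaborolane F6. Suzuki–Miyaura coupling of F5 with F6 (Pd(PPh3)4, aq. KOH, THF) gives the bis-silyl ether of 22, tert-butyl{[(2S,3S,4S,5E,7E,9E)-2,8-diethyl-4,6-dimethyl-10-phenyl-3-[(triethylsilyl)oxy]deca-5,7,9-trien-1-yl]oxy}dimethylsilane F7, and excess TBAF removes both silyl groups to give 22.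

Step 8. Material and enantiopurity may be lost while the free β-hydroxy aldehyde is handled and silylated (hemiacetal oligomers, enolisation or retro-aldol, β-elimination to 2-ethylacrolein). The fallback sets out from 14 and returns at 24; it never isolates the hydroxy aldehyde and installs the dienophile first. The hydroxymethylation is run with the enantiomeric (S)-catalyst, and (R)-2-(hydroxymethyl)butanal F8 is trapped in the same flask with ylide 13, so that the former aldehyde carbon becomes C3a and the hydroxymethyl carbon becomes C2; this gives methyl (S,E)-2-ethyl-4-(hydroxymethyl)hex-2-enoate F9. Dess–Martin oxidation gives methyl (S,E)-2-ethyl-4-formylhex-2-enoate F10, which is used at once because its α-centre is labile. Marshall propargylation with 4 (conditions of step 9) should give methyl (2E,4S,5R,6S)-2,4-diethyl-5-hydroxy-6-methylnon-2-en-7-ynoate F11, and hydrozirconation–Negishi coupling with 10 (conditions of step 10, short contact time to spare the enoate) gives 24.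

Further compounds
F1 | step 13 | (2E,4S,5S,6S,7E,9E,11E)-2,4,10-triethyl-6,8-dimethyl-12-phenyldodeca-2,7,9,11-tetraene-1,5-diol | CC[C@@H](/C=C(\CC)CO)[C@@H](O)[C@@H](C)/C=C(\C)/C=C(\CC)/C=C/c1ccccc1
F2 | step 13 | (2E,4S,5S,6S,7E,9E,11E)-2,4,10-triethyl-5-hydroxy-6,8-dimethyl-12-phenyldodeca-2,7,9,11-tetraenal | CC[C@@H](/C=C(\CC)C=O)[C@@H](O)[C@@H](C)/C=C(\C)/C=C(\CC)/C=C/c1ccccc1
F3 | step 13 | (1S,2S,3S,3aR,4R,5S,7aR)-3,4,5-triethyl-2-hydroxy-1,7-dimethyl-5-[(E)-2-phenylethenyl]-2,3,3a,4,5,7a-hexahydro-1H-indene-4-carbaldehyde | CC[C@@H]1[C@@H](O)[C@@H](C)[C@@H]2C(C)=C[C@@](/C=C/c3ccccc3)(CC)[C@](CC)(C=O)[C@H]21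
F4 | step 10 | tert-butyl{[(2S,3S,4S)-2-ethyl-4-methyl-3-[(triethylsilyl)oxy]hept-5-yn-1-yl]oxy}dimethylsilane | CC[C@@H](CO[Si](C)(C)C(C)(C)C)[C@@H](O[Si](CC)(CC)CC)[C@@H](C)C#CC
F5 | step 10 | tert-butyl{[(2S,3S,4S,5E)-2-ethyl-6-iodo-4-methyl-3-[(triethylsilyl)oxy]hept-5-en-1-yl]oxy}dimethylsilane | CC[C@@H](CO[Si](C)(C)C(C)(C)C)[C@@H](O[Si](CC)(CC)CC)[C@@H](C)/C=C(\C)I
F6 | step 10 | 2-[(1E,3E)-2-ethyl-4-phenylbuta-1,3-dien-1-yl]-4,4,5,5-tetramethyl-1,3,2-dioxaborolane | B1(OC(C)(C)C(C)(C)O1)/C=C(\CC)/C=C/c1ccccc1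
F7 | step 10 | tert-butyl{[(2S,3S,4S,5E,7E,9E)-2,8-diethyl-4,6-dimethyl-10-phenyl-3-[(triethylsilyl)oxy]deca-5,7,9-trien-1-yl]oxy}dimethylsilane | CC[C@@H](CO[Si](C)(C)C(C)(C)C)[C@@H](O[Si](CC)(CC)CC)[C@@H](C)/C=C(\C)/C=C(\CC)/C=C/c1ccccc1
F8 | step 8 | (R)-2-(hydroxymethyl)butanal | CC[C@H](CO)C=O
F9 | step 8 | methyl (S,E)-2-ethyl-4-(hydroxymethyl)hex-2-enoate | CC[C@@H](/C=C(\CC)C(=O)OC)CO
F10 | step 8 | methyl (S,E)-2-ethyl-4-formylhex-2-enoate | CC[C@@H](/C=C(\CC)C(=O)OC)C=O
F11 | step 8 | methyl (2E,4S,5R,6S)-2,4-diethyl-5-hydroxy-6-methylnon-2-en-7-ynoate | CC[C@@H](/C=C(\CC)C(=O)OC)[C@@H](O)[C@@H](C)C#CC
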